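**Strategy.** Ring A of the flavone is built around the pre-set benzylic stereocentre, not substituted afterwards. A 3-ethoxycyclobutenone carrying the (S)-CH(Ph)CH2CO2Me chain on its sp3 carbon is heated with (triisopropylsiloxy)ethyne. In one operation the alkyne carbons are inserted between the carbonyl carbon and the vinylic CH, and a benzene ring results in which the side-chain carbon (later C6) lies between a free OH and an OEt (later the C5 and C7 oxygens) and para to a silyloxy group (later O1 on C8a). Because only that para oxygen can be unmasked selectively, ring C can close in one direction only, giving the 6-substituted flavone.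

Key step: step 4

Remarks on the chemistry (position numbers are those of the flavone skeleton):
- (DHQ)2AQN is assumed to give the (R)-half-ester 2; if the rotation of 2 shows the opposite sense, the pseudo-enantiomeric (DHQD)2AQN is used and nothing else changes.
- (Triisopropylsiloxy)ethyne is treated as not purchasable and is made in step 3.
- The benzylic carbon keeps one spatial arrangement throughout; it reads R in 2, S in 4–6 and 12–15, and R from 16 on, only because CIP priorities change.

Step 1
Reactants: 1 3-phenylglutaric anhydride
Product: 2 (R)-5-methoxy-5-oxo-3-phenylpentanoic acid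
Conditions: MeOH (10 equiv), hydroquinine anthraquinone-1,4-diyl diether [(DHQ)2AQN, 20 mol %], Et2O, −40 °C; 1 M HCl wash
Reagents that add atoms: methanol, CO
Why: Cinchona-alkaloid-catalysed desymmetrising methanolysis of a prochiral cyclic anhydride, in which the quinuclidine nitrogen delivers methanol inside the chiral pocket to one of the two enantiotopic carbonyl groups and so fixes C3 as (R); one crystallisation of the acid as an amine salt is available to raise the enantiomeric purity.

Step 2
Reactants: 2 (R)-5-methoxy-5-oxo-3-phenylpentanoic acid; 3 ethoxyacetylene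
Product: 6 methyl (3S)-3-(2-ethoxy-4-oxocyclobut-2-en-1-yl)-3-phenylpropanoate (both ring epimers), via acid chloride 4 (not isolated), via ketene 5 (not isolated)
Conditions: (COCl)2 (1.3 equiv), DMF (cat.), CH2Cl2, 0 °C → rt; volatiles removed below 25 °C; then 3 (2.5 equiv), Et3N (1.3 equiv), Et2O, 0 °C → rt, slow addition of the acid chloride
Reagents that add atoms: none
Why: Vilsmeier-type chlorination gives 4 below room temperature (so the ester and acyl chloride ends do not exchange), triethylamine dehydrochlorinates it to aldoketene 5, and a thermal ketene–ynol ether [2+2] cycloaddition, with the nucleophilic CH of 3 attacking the ketene carbonyl carbon, should give the 3-ethoxy-4-substituted cyclobutenone; the benzylic centre is not α to a carbonyl and is untouched, and the new ring stereocentre is irrelevant because it becomes sp2 in step 4.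

Step 3
Reactants: 7 acetylene; 8 triisopropylsilyl trifluoromethanesulfonate
Product: 11 (triisopropylsiloxy)ethyne, via lithium acetylide 9 (not isolated), via lithium ethynolate 10 (not isolated)
Conditions: 7 (excess), n-BuLi (1.0 equiv), THF, −78 °C; LiOOt-Bu (1.1 equiv, from t-BuOOH and LiN(SiMe3)2, THF, −78 °C), −78 → −20 °C; then 8 (1.1 equiv), −78 → 0 °C; pentane extraction, kept cold under argon and used promptly
Reagents that add atoms: lithium tert-butyl peroxide, CC(C)(C)OO[Li]
Why: The acetylide attacks the electrophilic oxygen of the lithium peroxide (the established acetylide-to-ynolate oxidation), and the bulky silyl triflate should silylate the ynolate at oxygen, not at carbon, to give the siloxyalkyne.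

Step 4
Reactants: 6 methyl (3S)-3-(2-ethoxy-4-oxocyclobut-2-en-1-yl)-3-phenylpropanoate; 11 (triisopropylsiloxy)ethyne
Product: 16 methyl (R)-3-{2-ethoxy-6-hydroxy-4-[(triisopropylsilyl)oxy]phenyl}-3-phenylpropanoate, via vinylketene 12 (not isolated), via vinylcyclobutenone 13 (not isolated), via dienylketene 14 (not isolated), via cyclohexadienone 15 (not isolated)
Conditions: 11 (1.5 equiv), toluene (0.3 M), 80 °C, then 110 °C, argon
Reagents that add atoms: none
Why: Heating opens 6 by conrotatory 4π electrocyclic cleavage of its C1–C4 bond to vinylketene 12, whose ketene C=C adds [2+2] to the ynol ether with the ketene carbonyl carbon bonding to the alkyne CH and the α-carbon to the silyloxy-bearing carbon (13); a second 4π opening gives dienylketene 14, which cyclises and enolises (15, then 16). The closest known reaction type is the Danheiser benzannulation of cyclobutenones with siloxyalkynes to polyoxygenated phenols. The six-membered ring is closed by thermal disrotatory 6π electrocyclisation of the (Z)-dienylketene, joining the ketene carbon to the terminus that bears the side chain, after the two new C–C bonds have been made in the [2+2] event. No stereocentre is created: the benzylic centre lies one atom outside the reacting π system, has no acidic hydrogen and is carried through unchanged. The step needs regiocontrol, secured by the matched polarity of ketene (electrophilic carbonyl carbon) and ynol ether (nucleophilic CH), which puts OH and OEt beside the side chain and the silyloxy group para to it; it also needs outward rotation of the bulky C4 substituent on ring opening, which gives the diene geometry that can cyclise and keeps the benzylic hydrogen away from a 1,5-shift to the ketene. The excess of 11 keeps ketene 12 from acylating the phenol as it forms.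

Step 5
Reactants: 16 methyl (R)-3-{2-ethoxy-6-hydroxy-4-[(triisopropylsilyl)oxy]phenyl}-3-phenylpropanoate
Product: 17 methyl (R)-3-{2,6-diethoxy-4-[(triisopropylsilyl)oxy]phenyl}-3-phenylpropanoate
Conditions: EtI (3 equiv), K2CO3 (3 equiv), dry acetone, 50 °C
Reagents that add atoms: iodoethane, CCI
Why: Williamson etherification of the phenoxide; ethyl is chosen so that both oxygens beside the side chain carry the same group, which makes the two remaining ring CH positions equivalent for step 7 and lets one reagent clear both ethers at the end, while the aryl silyl ether tolerates dry carbonate.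

Step 6
Reactants: 17 methyl (R)-3-{2,6-diethoxy-4-[(triisopropylsilyl)oxy]phenyl}-3-phenylpropanoate
Product: 18 methyl (R)-3-(2,6-diethoxy-4-hydroxyphenyl)-3-phenylpropanoate
Conditions: n-Bu4NF (1.1 equiv), AcOH (1.1 equiv), THF, 0 °C
Reagents that add atoms: none
Why: Fluoride-induced Si–O cleavage, driven by the Si–F bond, frees only the oxygen para to the side chain, and the acetic acid buffer protects the methyl ester.

Step 7
Reactants: 18 methyl (R)-3-(2,6-diethoxy-4-hydroxyphenyl)-3-phenylpropanoate
Product: 20 methyl (R)-3-(3-acetyl-2,6-diethoxy-4-hydroxyphenyl)-3-phenylpropanoate, via difluoroboron chelate 19 (not isolated)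
Conditions: Ac2O (1.3 equiv), BF3·OEt2 (3 equiv), 1,2-dichloroethane, 0 → 50 °C; then NaOAc, MeOH/H2O, 50 °C
Reagents that add atoms: acetic anhydride, CC(=O)OC(C)=O
Why: BF3-mediated Friedel–Crafts C-acetylation (Fries-type if the O-acetate forms first) of a phloroglucinol-type phenol whose para position is blocked and whose two ortho positions are equivalent, so a single 2-hydroxyacetophenone should form; chelate 19 shields it from a second acylation until the work-up hydrolyses it.

Step 8
Reactants: 20 methyl (R)-3-(3-acetyl-2,6-diethoxy-4-hydroxyphenyl)-3-phenylpropanoate; 21 4-methoxybenzaldehyde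
Product: 22 (R)-3-{2,6-diethoxy-4-hydroxy-3-[(E)-3-(4-methoxyphenyl)prop-2-enoyl]phenyl}-3-phenylpropanoic acid
Conditions: 21 (1.3 equiv), KOH (50% aq., 15 equiv), EtOH, 0 °C → rt; then 1 M HCl to pH 3, 0 °C
Reagents that add atoms: potassium hydroxide, [K+].[OH-]
Why: Claisen–Schmidt condensation of the methyl ketone with the non-enolisable aldehyde gives the (E)-chalcone while hydroxide saponifies the methyl ester (BAc2) in the same pot; the benzylic centre has no hydrogen that hydroxide can remove.

Step 9
Reactants: 22 (R)-3-{2,6-diethoxy-4-hydroxy-3-[(E)-3-(4-methoxyphenyl)prop-2-enoyl]phenyl}-3-phenylpropanoic acid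
Product: 23 (R)-3-[5,7-diethoxy-2-(4-methoxyphenyl)-4-oxo-4H-chromen-6-yl]-3-phenylpropanoic acid
Conditions: I2 (10 mol %), DMSO, 120 °C
Reagents that add atoms: none
Why: Iodine-catalysed oxidative cyclisation of a 2'-hydroxychalcone (oxa-Michael closure, α-iodination, loss of HI, with DMSO regenerating I2); the only free phenol is the oxygen para to the side chain, so ring C should close solely to the 6-substituted flavone.

Step 10
Reactants: 23 (R)-3-[5,7-diethoxy-2-(4-methoxyphenyl)-4-oxo-4H-chromen-6-yl]-3-phenylpropanoic acid
Product: 24 (R)-3-[5,7-dihydroxy-2-(4-hydroxyphenyl)-4-oxo-4H-chromen-6-yl]-3-phenylpropanoic acid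
Conditions: BBr3 (8 equiv), CH2Cl2, −78 °C → rt; H2O, 0 °C; then LiOH (1 M aq.), THF, 0 °C, argon; 1 M HCl to pH 3, 0 °C, concentration without heating
Reagents that add atoms: none
Why: Lewis-acid ether cleavage (boron coordination, then bromide SN2 attack on the ethyl and methyl groups) should free all three phenols at or below room temperature without ionising the benzylic C–aryl bond, and the brief cold hydroxide stage hydrolyses the borate esters and would reopen any lactone closed onto a neighbouring phenol before the open acid is released.

**Compound list**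
1 | 3-phenylglutaric anhydride (4-phenyloxane-2,6-dione) | O=C1CC(c2ccccc2)CC(=O)O1 | starting material
2 | (R)-5-methoxy-5-oxo-3-phenylpentanoic acid | COC(=O)C[C@H](c1ccccc1)CC(=O)O | intermediate
3 | ethoxyacetylene | C#COCC | starting material
4 | methyl (S)-5-chloro-5-oxo-3-phenylpentanoate | COC(=O)C[C@H](c1ccccc1)CC(=O)Cl | intermediate
5 | methyl (S)-5-oxo-3-phenylpent-4-enoate (aldoketene) | COC(=O)C[C@H](c1ccccc1)C=C=O | intermediate
6 | methyl (3S)-3-(2-ethoxy-4-oxocyclobut-2-en-1-yl)-3-phenylpropanoate, both epimers at the ring carbon | COC(=O)C[C@H](c1ccccc1)C1C(=O)C=C1OCC | intermediate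
7 | acetylene | C#C | starting material
8 | triisopropylsilyl trifluoromethanesulfonate | CC(C)[Si](OS(=O)(=O)C(F)(F)F)(C(C)C)C(C)C | starting material
9 | lithium acetylide | [Li]C#C | intermediate
10 | lithium ethynolate | [Li]OC#C | intermediate
11 | (triisopropylsiloxy)ethyne | C#CO[Si](C(C)C)(C(C)C)C(C)C | intermediate
12 | methyl (3S,4Z)-5-ethoxy-7-oxo-3-phenylhepta-4,6-dienoate (vinylketene) | COC(=O)C[C@H](c1ccccc1)/C=C(OCC)/C=C=O | intermediate
13 | methyl (3S,4Z)-5-ethoxy-5-{4-oxo-2-[(triisopropylsilyl)oxy]cyclobut-2-en-1-yl}-3-phenylpent-4-enoate, either ring epimer | COC(=O)C[C@H](c1ccccc1)/C=C(OCC)/C1C(=O)C=C1O[Si](C(C)C)(C(C)C)C(C)C | intermediate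
14 | methyl (3S,4Z,6E)-5-ethoxy-9-oxo-3-phenyl-7-[(triisopropylsilyl)oxy]nona-4,6,8-trienoate (dienylketene) | COC(=O)C[C@H](c1ccccc1)/C=C(OCC)/C=C(O[Si](C(C)C)(C(C)C)C(C)C)\C=C=O | intermediate
15 | methyl (3S)-3-{2-ethoxy-6-oxo-4-[(triisopropylsilyl)oxy]cyclohexa-2,4-dien-1-yl}-3-phenylpropanoate, either ring epimer | COC(=O)C[C@H](c1ccccc1)C1C(=O)C=C(O[Si](C(C)C)(C(C)C)C(C)C)C=C1OCC | intermediate
16 | methyl (R)-3-{2-ethoxy-6-hydroxy-4-[(triisopropylsilyl)oxy]phenyl}-3-phenylpropanoate | COC(=O)C[C@H](c1ccccc1)c1c(O)cc(O[Si](C(C)C)(C(C)C)C(C)C)cc1OCC | intermediate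
17 | methyl (R)-3-{2,6-diethoxy-4-[(triisopropylsilyl)oxy]phenyl}-3-phenylpropanoate | COC(=O)C[C@H](c1ccccc1)c1c(OCC)cc(O[Si](C(C)C)(C(C)C)C(C)C)cc1OCC | intermediate
18 | methyl (R)-3-(2,6-diethoxy-4-hydroxyphenyl)-3-phenylpropanoate | COC(=O)C[C@H](c1ccccc1)c1c(OCC)cc(O)cc1OCC | intermediate
19 | difluoroboron chelate of 20 (BF2 bridging the phenolate and acetyl oxygens) | COC(=O)C[C@H](c1ccccc1)c1c(OCC)cc2O[B-](F)(F)[O+]=C(C)c2c1OCC | intermediate
20 | methyl (R)-3-(3-acetyl-2,6-diethoxy-4-hydroxyphenyl)-3-phenylpropanoate | COC(=O)C[C@H](c1ccccc1)c1c(OCC)cc(O)c(C(C)=O)c1OCC | intermediate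
21 | 4-methoxybenzaldehyde | COc1ccc(C=O)cc1 | starting material
22 | (R)-3-{2,6-diethoxy-4-hydroxy-3-[(E)-3-(4-methoxyphenyl)prop-2-enoyl]phenyl}-3-phenylpropanoic acid | OC(=O)C[C@H](c1ccccc1)c1c(OCC)cc(O)c(C(=O)/C=C/c2ccc(OC)cc2)c1OCC | intermediate
23 | (R)-3-[5,7-diethoxy-2-(4-methoxyphenyl)-4-oxo-4H-chromen-6-yl]-3-phenylpropanoic acid | OC(=O)C[C@H](c1ccccc1)c1c(OCC)cc2oc(-c3ccc(OC)cc3)cc(=O)c2c1OCC | intermediate
24 | (R)-3-[5,7-dihydroxy-2-(4-hydroxyphenyl)-4-oxo-4H-chromen-6-yl]-3-phenylpropanoic acid | O=C(O)C[C@H](c1ccccc1)c1c(O)cc2oc(-c3ccc(O)cc3)cc(=O)c2c1O | target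

**Step count.** Total: 10 steps. Longest linear sequence: 9 steps (steps 1, 2 and 4–10); step 3 is a one-step side branch.

**Steps most likely to fail**

Step 4. The ring opening may rotate the side chain inward, which allows a 1,5-hydrogen shift from the stereogenic carbon to the ketene. The vinylketene may also acylate the phenol as it forms, or the siloxyalkyne may decay thermally before it is captured. The fallback gives up ring construction and attaches a bought arene to the stereocentre. It sets out from silyl triflate 8. Purchased 3,5-diethoxyphenol F1 is silylated (8, 2,6-lutidine, CH2Cl2) to (3,5-diethoxyphenoxy)triisopropylsilane F2. n-BuLi/TMEDA in THF at 0 °C lithiates the position between the two ethoxy groups to give {2,6-diethoxy-4-[(triisopropylsilyl)oxy]phenyl}lithium F3, which MgBr2·OEt2 converts into the corresponding arylmagnesium bromide F4. Conjugate addition of F4, mediated by CuBr·SMe2, to (R)-4-phenyl-3-[(E)-3-phenylprop-2-enoyl]oxazolidin-2-one F5 (from cinnamoyl chloride and the lithiated auxiliary) should occur on the face of the chelated s-cis enoyl imide remote from the 4-phenyl group. This should give (R)-3-[(R)-3-{2,6-diethoxy-4-[(triisopropylsilyl)oxy]phenyl}-3-phenylpropanoyl]-4-phenyloxazolidin-2-one F6. MeOMgBr in MeOH at 0 °C exchanges the auxiliary for methoxide, and the material comes back to the route at 17.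

Step 3. Monolithium acetylide may disproportionate to insoluble dilithium acetylide on warming, before oxygen transfer is complete, and silylation may drift from oxygen to carbon. The fallback reaches the same ynolate without an acetylide, by a Kowalski-type rearrangement. It sets out from silyl triflate 8 and purchased ethyl formate. Dibromomethane and lithium 2,2,6,6-tetramethylpiperidide in THF at −78 °C give dibromomethyllithium F7, which adds to ethyl formate; loss of ethoxide and deprotonation give lithium 2,2-dibromoethen-1-olate F8. n-BuLi then exchanges one bromine for lithium, and the carbenoid rearranges by 1,2-hydrogen shift with loss of LiBr to lithium ethynolate 10. Silylation with 8 as in step 3 returns the route at 11.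

Step 2. Under amine the aldoketene may dimerise or acylate its own product faster than it adds to the ynol ether, and a warm half-ester chloride may exchange its two carbonyl ends through a cyclic acyloxonium ion, eroding the enantiomeric purity. The fallback makes the same ketene without base and without an acid chloride, by Wolff rearrangement. It sets out from ethoxyacetylene 3 and purchased (R)-phenylsuccinic acid F9. Fischer mono-esterification (MeOH, cat. AcCl, 0 °C) at the unhindered CH2CO2H should give (R)-4-methoxy-4-oxo-2-phenylbutanoic acid F10. Isobutyl chloroformate and N-methylmorpholine in THF at −20 °C give the mixed isobutyl carbonic anhydride F11, and diazomethane converts it into methyl (R)-5-diazo-4-oxo-3-phenylpentanoate F12. Irradiation (Pyrex-filtered Hg lamp, CH2Cl2, rt) in the presence of 3 triggers the Wolff rearrangement, in which the stereogenic carbon migrates with retention to give ketene 5. The ketene is trapped in the same flask, and the route is rejoined at 6.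

Further compounds
F1 | step 4 | 3,5-diethoxyphenol | CCOc1cc(O)cc(OCC)c1
F2 | step 4 | (3,5-diethoxyphenoxy)triisopropylsilane | CCOc1cc(O[Si](C(C)C)(C(C)C)C(C)C)cc(OCC)c1
F3 | step 4 | {2,6-diethoxy-4-[(triisopropylsilyl)oxy]phenyl}lithium | [Li]c1c(OCC)cc(O[Si](C(C)C)(C(C)C)C(C)C)cc1OCC
F4 | step 4 | {2,6-diethoxy-4-[(triisopropylsilyl)oxy]phenyl}magnesium bromide | Br[Mg]c1c(OCC)cc(O[Si](C(C)C)(C(C)C)C(C)C)cc1OCC
F5 | step 4 | (R)-4-phenyl-3-[(E)-3-phenylprop-2-enoyl]oxazolidin-2-one | O=C(/C=C/c1ccccc1)N1C(=O)OC[C@H]1c1ccccc1
F6 | step 4 | (R)-3-[(R)-3-{2,6-diethoxy-4-[(triisopropylsilyl)oxy]phenyl}-3-phenylpropanoyl]-4-phenyloxazolidin-2-one | O=C(C[C@H](c1ccccc1)c1c(OCC)cc(O[Si](C(C)C)(C(C)C)C(C)C)cc1OCC)N1C(=O)OC[C@H]1c1ccccc1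
F7 | step 3 | dibromomethyllithium | [Li]C(Br)Br
F8 | step 3 | lithium 2,2-dibromoethen-1-olate | [Li]OC=C(Br)Br
F9 | step 2 | (R)-phenylsuccinic acid | OC(=O)C[C@H](c1ccccc1)C(=O)O
F10 | step 2 | (R)-4-methoxy-4-oxo-2-phenylbutanoic acid | COC(=O)C[C@H](c1ccccc1)C(=O)O
F11 | step 2 | (R)-4-methoxy-4-oxo-2-phenylbutanoic isobutyl carbonic anhydride | COC(=O)C[C@H](c1ccccc1)C(=O)OC(=O)OCC(C)C
F12 | step 2 | methyl (R)-5-diazo-4-oxo-3-phenylpentanoate | COC(=O)C[C@H](c1ccccc1)C(=O)C=[N+]=[N-]
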